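**Plan**
- Feature: in ring A, the acyl carbon on C4a together with C6–OMe, C7–OH and C8–OMe is the substitution pattern of acetosyringone. Only the oxygens on C5 and C8a are absent, and these carbons are the two symmetry-equivalent positions ortho to the ketone.
- Cuts: O1–C2 (cyclodehydration) and C2–C3 (enolate C-aroylation) open ring C to a 2,6-dihydroxyacetophenone and an isovanillic acid chloride. C5–O and C8a–O are then cut back to two aryl C–H bonds.
- Forward: rings A and B are bought. C5–O and C8a–O are made together by an oxime-ether-directed, Pd-catalysed double C–H acetoxylation. The C2–C3 bond then joins the halves, and the pyranone ring C closes last.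
- Stereochemistry: none to set. Only the E geometry of the oxime ether matters (its nitrogen lone pair must face the ring), and it is erased on hydrolysis.
- Protection: pivalates on O7 and O3' only, both removed in the last step.

Key step: step 3

Remark: acerosin has no stereocentre and no stereogenic axis, so the "single enantiomer" is simply the achiral compound. Oxime ethers 7 and 8 are drawn E, and any E/Z isomerisation there would be without consequence.

**Route**

Step 1
Reactants: 1 acetosyringone; 2 pivaloyl chloride
Product: 3 4-acetyl-2,6-dimethoxyphenyl pivalate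
Conditions: PivCl (1.2 equiv), Et3N, DMAP (cat.), CH2Cl2, 0 °C → rt
Reagents that add atoms: pivaloyl chloride (2), CC(C)(C)C(=O)Cl
Why: DMAP-catalysed O-acylation (nucleophilic acyl substitution) of the only free phenol should proceed despite the two flanking methoxy groups and installs the ester that later shields the ring from iodine(III).

Step 2
Reactants: 3 4-acetyl-2,6-dimethoxyphenyl pivalate; 4 O-methylhydroxylamine hydrochloride
Product: 5 4-[(1E)-N-methoxyethanimidoyl]-2,6-dimethoxyphenyl pivalate
Conditions: MeONH2·HCl (1.5 equiv), NaOAc, EtOH, 60 °C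
Reagents that add atoms: O-methylhydroxylamine hydrochloride (4), CON.Cl
Why: Oxime ether condensation of an unhindered aryl methyl ketone under buffered conditions should leave the hindered aryl pivalate alone and give the thermodynamically preferred E isomer (methoxy anti to the ring), the one whose nitrogen lone pair points at the ortho C–H bonds.

Step 3
Reactants: 5 4-[(1E)-N-methoxyethanimidoyl]-2,6-dimethoxyphenyl pivalate; 6 (diacetoxyiodo)benzene
Product: 7 3,5-diacetoxy-4-[(1E)-N-methoxyethanimidoyl]-2,6-dimethoxyphenyl pivalate
Conditions: Pd(OAc)2 (10 mol %), PhI(OAc)2 (3 equiv), AcOH/Ac2O (1:1), 100 °C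
Reagents that add atoms: (diacetoxyiodo)benzene (6), CC(=O)OI(OC(C)=O)c1ccccc1
Why: The oxime nitrogen binds Pd(OAc)2 and acetate-assisted concerted metalation–deprotonation at an ortho C–H gives a five-membered palladacycle, which PhI(OAc)2 oxidises to a high-valent palladium acetate that forms the C–O bond by reductive elimination and returns Pd(II); rotation about the aryl–C(=N) bond then presents the second, equivalent ortho C–H and the cycle repeats. The closest known reaction is the Pd(II)-catalysed O-methyl-oxime-directed ortho C–H acetoxylation of aryl ketoxime ethers with PhI(OAc)2 in AcOH/Ac2O, in which substrates with two open ortho positions go on to the diacetate when oxidant is in excess. No ring is closed (the palladacycle is transient) and no stereocentre is formed. The selectivity needed is ortho-only, twofold oxygenation without oxidation of the oxygen-rich ring: the ring of 5 has no other C–H, the oxime C-methyl cannot reach a five-membered palladacycle, the pivalate blocks the phenol-to-quinone pathway, and Ac2O keeps the medium dry so that neither the oxime ether nor the new aryl acetates hydrolyse. The methoxy groups flanking both reacting positions are expected to slow palladation, which is why a raised catalyst loading, three equivalents of oxidant and 100 °C are planned.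

Step 4
Reactants: 7 3,5-diacetoxy-4-[(1E)-N-methoxyethanimidoyl]-2,6-dimethoxyphenyl pivalate
Product: 9 4-acetyl-3,5-dihydroxy-2,6-dimethoxyphenyl pivalate, via dihydroxy oxime ether 8 (not isolated)
Conditions: 6 M aq. HCl/1,4-dioxane (1:1), 80 °C, Ar
Reagents that add atoms: water, O
Why: Acid-catalysed ester hydrolysis should remove the two acetates first, after which the now planar, hydrogen-bonded oxime ether 8 undergoes oxime ether hydrolysis (driven by protonation of the released methoxyamine), while the tert-butyl ester between two methoxy groups hydrolyses far more slowly.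

Step 5
Reactants: 10 isovanillic acid; 2 pivaloyl chloride
Product: 11 4-methoxy-3-(pivaloyloxy)benzoic acid
Conditions: PivCl (1.2 equiv), NaOH (2.2 equiv), H2O/THF, 0 °C; then 1 M HCl
Reagents that add atoms: pivaloyl chloride (2), CC(C)(C)C(=O)Cl
Why: Schotten–Baumann acylation, in which the phenoxide is far more nucleophilic than the carboxylate in water, any mixed anhydride is hydrolysed, and acidification returns the free acid.

Step 6
Reactants: 11 4-methoxy-3-(pivaloyloxy)benzoic acid
Product: 12 4-methoxy-3-(pivaloyloxy)benzoyl chloride
Conditions: (COCl)2 (1.5 equiv), DMF (cat.), CH2Cl2, 0 °C → rt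
Reagents that add atoms: oxalyl chloride, O=C(Cl)C(=O)Cl
Why: Acid chloride formation through the Vilsmeier-type chloroiminium species is mild enough to leave the aryl pivalate untouched.

Step 7
Reactants: 9 4-acetyl-3,5-dihydroxy-2,6-dimethoxyphenyl pivalate; 12 4-methoxy-3-(pivaloyloxy)benzoyl chloride
Product: 13 3,5-dihydroxy-2,6-dimethoxy-4-{3-[4-methoxy-3-(pivaloyloxy)phenyl]-3-oxopropanoyl}phenyl pivalate
Conditions: LiHMDS (4.2 equiv), THF, −78 → −10 °C; then 12 (1.05 equiv), −78 °C → rt; aq. HCl work-up
Reagents that add atoms: none
Why: Claisen-type C-acylation of a lithium polyanion (the LiHMDS variant of flavone synthesis that bypasses the Baker–Venkataraman ester): both phenols and the methyl ketone are deprotonated, the enolate carbon is the most nucleophilic site and attacks the aroyl chloride, and the fourth equivalent of base takes up the acidic β-diketone so that it is not acylated again.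

Step 8
Reactants: 13 3,5-dihydroxy-2,6-dimethoxy-4-{3-[4-methoxy-3-(pivaloyloxy)phenyl]-3-oxopropanoyl}phenyl pivalate
Product: 14 5-hydroxy-6,8-dimethoxy-2-[4-methoxy-3-(pivaloyloxy)phenyl]-4-oxo-4H-chromen-7-yl pivalate
Conditions: AcOH, H2SO4 (cat.), 95 °C
Reagents that add atoms: none
Why: Acid-catalysed cyclodehydration of an o-hydroxyaryl β-diketone (the closing step of a Baker–Venkataraman-type flavone synthesis) forms O1–C2 by addition of a phenol to the aroyl carbonyl and loss of water, and because the two phenols are equivalent only one flavone can result.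

Step 9
Reactants: 14 5-hydroxy-6,8-dimethoxy-2-[4-methoxy-3-(pivaloyloxy)phenyl]-4-oxo-4H-chromen-7-yl pivalate
Product: 15 acerosin (5,7-dihydroxy-2-(3-hydroxy-4-methoxyphenyl)-6,8-dimethoxy-4H-chromen-4-one)
Conditions: NaOMe (6 equiv), MeOH/THF, 0 → 40 °C, Ar; then aq. HCl to pH 4
Reagents that add atoms: none
Why: Zemplén-type methanolysis (transesterification) should cleave both aryl pivalates, whose phenoxides are good leaving groups (O7 is vinylogous to the C4 carbonyl), while the deprotonated 5-hydroxyflavone resists methoxide addition at C2.

**Compound list**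
1 | acetosyringone | CC(=O)c1cc(OC)c(O)c(OC)c1 | starting material
2 | pivaloyl chloride | CC(C)(C)C(=O)Cl | starting material
3 | 4-acetyl-2,6-dimethoxyphenyl pivalate | CC(=O)c1cc(OC)c(OC(=O)C(C)(C)C)c(OC)c1 | intermediate
4 | O-methylhydroxylamine hydrochloride | CON.Cl | starting material
5 | 4-[(1E)-N-methoxyethanimidoyl]-2,6-dimethoxyphenyl pivalate | CO/N=C(\C)c1cc(OC)c(OC(=O)C(C)(C)C)c(OC)c1 | intermediate
6 | (diacetoxyiodo)benzene | CC(=O)OI(OC(C)=O)c1ccccc1 | starting material
7 | 3,5-diacetoxy-4-[(1E)-N-methoxyethanimidoyl]-2,6-dimethoxyphenyl pivalate | CO/N=C(\C)c1c(OC(C)=O)c(OC)c(OC(=O)C(C)(C)C)c(OC)c1OC(C)=O | intermediate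
8 | 3,5-dihydroxy-4-[(1E)-N-methoxyethanimidoyl]-2,6-dimethoxyphenyl pivalate | CO/N=C(\C)c1c(O)c(OC)c(OC(=O)C(C)(C)C)c(OC)c1O | intermediate
9 | 4-acetyl-3,5-dihydroxy-2,6-dimethoxyphenyl pivalate | CC(=O)c1c(O)c(OC)c(OC(=O)C(C)(C)C)c(OC)c1O | intermediate
10 | isovanillic acid | COc1ccc(C(=O)O)cc1O | starting material
11 | 4-methoxy-3-(pivaloyloxy)benzoic acid | COc1ccc(C(=O)O)cc1OC(=O)C(C)(C)C | intermediate
12 | 4-methoxy-3-(pivaloyloxy)benzoyl chloride | COc1ccc(C(Cl)=O)cc1OC(=O)C(C)(C)C | intermediate
13 | 3,5-dihydroxy-2,6-dimethoxy-4-{3-[4-methoxy-3-(pivaloyloxy)phenyl]-3-oxopropanoyl}phenyl pivalate | COc1ccc(C(=O)CC(=O)c2c(O)c(OC)c(OC(=O)C(C)(C)C)c(OC)c2O)cc1OC(=O)C(C)(C)C | intermediate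
14 | 5-hydroxy-6,8-dimethoxy-2-[4-methoxy-3-(pivaloyloxy)phenyl]-4-oxo-4H-chromen-7-yl pivalate | COc1ccc(-c2cc(=O)c3c(O)c(OC)c(OC(=O)C(C)(C)C)c(OC)c3o2)cc1OC(=O)C(C)(C)C | intermediate
15 | acerosin | COc1ccc(-c2cc(=O)c3c(O)c(OC)c(O)c(OC)c3o2)cc1O | target

**Step count**
Total: 9 steps. Longest linear sequence: 7 steps (1, 2, 3, 4, 7, 8, 9); steps 5 and 6 form the two-step ring-B branch.

**Steps most likely to fail**

Step 3. The second cyclopalladation may stall. Each reacting C–H is flanked by a methoxy group, and after the first acetoxylation the oxime methyl clashes with the new ortho acetate in the planar palladacycle. The oxygen-rich ring could also be over-oxidised by iodine(III). The fallback brings the oxygens in through halogen instead of through palladacycles. Setting out from 3, electrophilic dibromination (NBS 2.2 equiv, MeCN, rt → 50 °C; both open positions are ortho to one methoxy and para to the other) should give 4-acetyl-3,5-dibromo-2,6-dimethoxyphenyl pivalate F1. Copper-catalysed hydroxylation of both ketone-activated aryl bromides (CuI, 1,10-phenanthroline, aq. KOH, DMSO, 100 °C, Ar), which also saponifies the pivalate, should give 2,4,6-trihydroxy-3,5-dimethoxyacetophenone F2. Pivaloylation of the one hydroxyl that is not hydrogen-bonded to the ketone (PivCl 1.0 equiv, Et3N, CH2Cl2, −20 °C) comes back to the route at 9.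

Step 4. Hydrolysis of the oxime ether may be slow, so that the time in hot acid needed for full conversion starts to hydrolyse the pivalate, or an o-hydroxyaryl oxime may close to a benzisoxazole. The fallback separates the two events and cleaves the N–O bond reductively. From 7, K2CO3 in MeOH at 0 °C removes only the acetates to give 8, this time isolated. Buffered aqueous TiCl3 (NH4OAc, THF, rt) should reduce the N–OMe bond to the N–H ketimine 3,5-dihydroxy-4-ethanimidoyl-2,6-dimethoxyphenyl pivalate F3. Stirring F3 with dilute aqueous HCl at room temperature hydrolyses it and rejoins the route at 9.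

Step 7. O-acylation of the phenoxides or acyl transfer involving the pivalates may compete with C-acylation of the enolate, or the diketone may be acylated a second time. The fallback is the classical intramolecular route. From 9 and 12, mono-O-aroylation (12 1.0 equiv, Et3N, DMAP cat., CH2Cl2, −20 °C; the second phenol stays chelated to the ketone) should give 2-acetyl-3-hydroxy-4,6-dimethoxy-5-(pivaloyloxy)phenyl 4-methoxy-3-(pivaloyloxy)benzoate F4. A Baker–Venkataraman O→C aroyl shift (KOtBu 3 equiv, THF, 0 °C → rt) then rejoins the route at 13.

**Further compounds**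
F1 | step 3 | 4-acetyl-3,5-dibromo-2,6-dimethoxyphenyl pivalate | CC(=O)c1c(Br)c(OC)c(OC(=O)C(C)(C)C)c(OC)c1Br
F2 | step 3 | 2,4,6-trihydroxy-3,5-dimethoxyacetophenone | CC(=O)c1c(O)c(OC)c(O)c(OC)c1O
F3 | step 4 | 3,5-dihydroxy-4-ethanimidoyl-2,6-dimethoxyphenyl pivalate | CC(=N)c1c(O)c(OC)c(OC(=O)C(C)(C)C)c(OC)c1O
F4 | step 7 | 2-acetyl-3-hydroxy-4,6-dimethoxy-5-(pivaloyloxy)phenyl 4-methoxy-3-(pivaloyloxy)benzoate | CC(=O)c1c(O)c(OC)c(OC(=O)C(C)(C)C)c(OC)c1OC(=O)c1ccc(OC)c(OC(=O)C(C)(C)C)c1
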